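**Retrosynthetic overview**
- The acid comes from its methyl ester by saponification. The oxane is the only ring and is closed in the second-to-last step.
- Key step: cobalt-catalysed radical 6-exo cyclisation of a primary alkyl iodide onto a β-alkoxymethacrylate, ended by loss of a hydrogen atom from the α-methyl group. It forms C2–C3, sets C2 trans to C5 and gives the α-methylene ester in one operation.
- The iodide comes from anti-Markovnikov hydrozirconation–iodination of a vinyl group. The enol ether comes from O-alkylation of methyl 2-formylpropanoate with a homoallylic bromide.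
- C5 is set by copper-catalysed asymmetric SN2′ alkylation of (E)-1,4-dibromobut-2-ene with the homofarnesyl Grignard reagent.
- Homofarnesyl bromide comes from two iterative Negishi couplings of homoallylic zinc reagents with (E)-5-bromo-2-iodopent-2-ene, itself made from pent-3-yn-1-ol.

Assumption: compound 13 is bought as a catalogue compound, and the Taniaphos enantiomer used in step 5 is the one that gives R at C5 (both enantiomers are sold; the sense is confirmed on the first run).

**Route**

Step 1
Reactants: 1 pent-3-yn-1-ol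
Product: 2 5-bromopent-2-yne
Conditions: CBr4, PPh3, CH2Cl2, 0 °C to 23 °C
Reagents that add atoms: carbon tetrabromide, BrC(Br)(Br)Br
Why: Appel bromination of a primary alcohol leaves the internal alkyne untouched and creates no stereocentre.

Step 2
Reactants: 2 5-bromopent-2-yne
Product: 4 (2E)-5-bromo-2-iodopent-2-ene, via alkenylzirconocene chloride 3 (not isolated)
Conditions: Cp2Zr(H)Cl (1.5 equiv), THF, 23 °C then 45 °C; then I2, THF, 0 °C
Reagents that add atoms: iodine, II
Why: Syn-hydrozirconation of the 2-alkyne puts zirconium on the less hindered methyl-bearing carbon (excess reagent equilibrates the regioisomers to about 95:5 or better), and iodinolysis with retention gives the E-iodide (hydrozirconation–iodination).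

Step 3
Reactants: 5 5-bromo-2-methylpent-2-ene; 4 (2E)-5-bromo-2-iodopent-2-ene
Product: 7 (3E)-1-bromo-4,8-dimethylnona-3,7-diene, via homoprenylzinc bromide 6 (not isolated)
Conditions: Zn dust, I2 (5 mol %), DMA, 70 °C, decant from Zn; then 4 (0.8 equiv), PdCl2(dppf) (3 mol %), THF, 40 °C
Reagents that add atoms: none
Why: Negishi coupling, in which zerovalent palladium inserts into the alkenyl C–I bond far faster than into the primary C–Br bond and the alkene geometry is retained.

Step 4
Reactants: 7 (3E)-1-bromo-4,8-dimethylnona-3,7-diene; 4 (2E)-5-bromo-2-iodopent-2-ene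
Product: 9 (3E,7E)-1-bromo-4,8,12-trimethyltrideca-3,7,11-triene, via homogeranylzinc bromide 8 (not isolated)
Conditions: Zn dust, I2 (5 mol %), DMA, 70 °C, decant from Zn; then 4 (0.8 equiv), PdCl2(dppf) (3 mol %), THF, 40 °C
Reagents that add atoms: none
Why: Second Negishi coupling of the same kind, which adds the next isoprenoid unit with retention of the E geometry of both partners.

Step 5
Reactants: 9 (3E,7E)-1-bromo-4,8,12-trimethyltrideca-3,7,11-triene; 10 (2E)-1,4-dibromobut-2-ene
Product: 12 (3R,6E,10E)-3-(bromomethyl)-7,11,15-trimethylhexadeca-1,6,10,14-tetraene, via homofarnesylmagnesium bromide 11 (not isolated)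
Conditions: Mg, Et2O, 35 °C; then slow addition to 10 (1.5 equiv), CuBr·SMe2 (3 mol %), Taniaphos (3.6 mol %), CH2Cl2, −75 °C
Reagents that add atoms: none
Why: Copper-catalysed asymmetric allylic alkylation (anti SN2′) of the symmetric dibromide, in which the chiral monovalent copper–diphosphine complex selects one face of the alkene during γ-attack and so sets C5 as R; the remaining bromide is homoallylic and does not react further.

Step 6
Reactants: 12 (3R,6E,10E)-3-(bromomethyl)-7,11,15-trimethylhexadeca-1,6,10,14-tetraene; 13 methyl 2-methyl-3-oxopropanoate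
Product: 15 methyl (2E)-3-{[(2R,5E,9E)-2-ethenyl-6,10,14-trimethylpentadeca-5,9,13-trien-1-yl]oxy}-2-methylprop-2-enoate, via cesium enolate 14 (not isolated)
Conditions: 13 (2 equiv), Cs2CO3 (2 equiv), NaI (20 mol %), DMF, 55 °C
Reagents that add atoms: none
Why: O-alkylation of an α-substituted formyl ester enolate, where C-alkylation would need a quaternary centre, so the unhindered oxygen reacts as in the preparation of alkoxymethylene derivatives and β-methoxyacrylates; C5 is not touched, and any Z enol ether converges with the E isomer in step 8.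

Step 7
Reactants: 15 methyl (2E)-3-{[(2R,5E,9E)-2-ethenyl-6,10,14-trimethylpentadeca-5,9,13-trien-1-yl]oxy}-2-methylprop-2-enoate
Product: 17 methyl (2E)-3-{[(2R,5E,9E)-2-(2-iodoethyl)-6,10,14-trimethylpentadeca-5,9,13-trien-1-yl]oxy}-2-methylprop-2-enoate, via alkylzirconocene chloride 16 (not isolated)
Conditions: Cp2Zr(H)Cl (1.2 equiv), THF, 23 °C, 30 min; then I2, THF, −20 °C
Reagents that add atoms: iodine, II
Why: Hydrozirconation with Cp2Zr(H)Cl picks the monosubstituted alkene over the trisubstituted alkenes, the push–pull enol ether and the ester, places zirconium on the terminal carbon, and iodinolysis gives the primary iodide (hydrozirconation–iodination); the stereocentre is untouched.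

Step 8
Reactants: 17 methyl (2E)-3-{[(2R,5E,9E)-2-(2-iodoethyl)-6,10,14-trimethylpentadeca-5,9,13-trien-1-yl]oxy}-2-methylprop-2-enoate
Product: 18 methyl 2-[(2S,5R)-5-[(3E,7E)-4,8,12-trimethyltrideca-3,7,11-trien-1-yl]oxan-2-yl]prop-2-enoate
Conditions: Co(dmgH)2(py)SnPh3 (15 mol %), i-Pr2NEt (2 equiv), MeCN (0.01 M), blue LEDs, 23 °C
Reagents that add atoms: none
Why: Proposed new method: monovalent cobalt displaces iodide, visible light homolyses the alkyl–cobalt bond, and the primary C3 radical closes 6-exo onto the β-carbon of the β-alkoxymethacrylate through a chair transition state with the C5 chain and the acceptor both equatorial (2,5-trans, C2 = S, expected about 6:1 to 10:1, minor cis isomer removed on AgNO3-impregnated silica); divalent cobalt then removes a hydrogen atom from the accessible α-methyl group of the tertiary ester radical to give the α-methylene ester, and the amine deprotonates the trivalent cobalt hydride back to monovalent cobalt before it can re-add; the closest known reactions are the radical cyclisation of β-alkoxyacrylates to oxanes, the cobalt-catalysed alkyl-Heck cyclisation of alkyl iodides under visible light, and catalytic chain transfer in methacrylate polymerisation, which removes hydrogen from the α-methyl group.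

Step 9
Reactants: 18 methyl 2-[(2S,5R)-5-[(3E,7E)-4,8,12-trimethyltrideca-3,7,11-trien-1-yl]oxan-2-yl]prop-2-enoate
Product: 20 2-[(2S,5R)-5-[(3E,7E)-4,8,12-trimethyltrideca-3,7,11-trien-1-yl]oxan-2-yl]prop-2-enoic acid, via lithium carboxylate 19 (not isolated)
Conditions: LiOH, THF/MeOH/H2O, 23 °C; then 1 M HCl, 0 °C
Reagents that add atoms: lithium hydroxide, [Li+].[OH-]
Why: Saponification of the methyl ester, in which neither stereocentre is epimerisable and the brief cold acidification does not affect the trisubstituted alkenes.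

**Compound list**

1 | pent-3-yn-1-ol | CC#CCCO | starting material
2 | 5-bromopent-2-yne | CC#CCCBr | intermediate
3 | [(2E)-5-bromopent-2-en-2-yl]chlorobis(cyclopentadienyl)zirconium (Zr on C2, cis to the vinyl H) | C/C(=C\CCBr)[Zr](Cl)(C1C=CC=C1)C1C=CC=C1 | intermediate (not isolated)
4 | (2E)-5-bromo-2-iodopent-2-ene | C/C(I)=C\CCBr | intermediate
5 | 5-bromo-2-methylpent-2-ene | CC(C)=CCCBr | starting material
6 | (4-methylpent-3-en-1-yl)zinc bromide | CC(C)=CCC[Zn]Br | intermediate (not isolated)
7 | (3E)-1-bromo-4,8-dimethylnona-3,7-diene | CC(C)=CCC/C(C)=C/CCBr | intermediate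
8 | [(3E)-4,8-dimethylnona-3,7-dien-1-yl]zinc bromide | CC(C)=CCC/C(C)=C/CC[Zn]Br | intermediate (not isolated)
9 | (3E,7E)-1-bromo-4,8,12-trimethyltrideca-3,7,11-triene | CC(C)=CCC/C(C)=C/CC/C(C)=C/CCBr | intermediate
10 | (2E)-1,4-dibromobut-2-ene | BrC/C=C/CBr | starting material
11 | [(3E,7E)-4,8,12-trimethyltrideca-3,7,11-trien-1-yl]magnesium bromide | CC(C)=CCC/C(C)=C/CC/C(C)=C/CC[Mg]Br | intermediate (not isolated)
12 | (3R,6E,10E)-3-(bromomethyl)-7,11,15-trimethylhexadeca-1,6,10,14-tetraene | C=C[C@@H](CC/C=C(\C)CC/C=C(\C)CCC=C(C)C)CBr | intermediate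
13 | methyl 2-methyl-3-oxopropanoate (methyl 2-formylpropanoate) | COC(=O)C(C)C=O | starting material
14 | cesium 3-methoxy-2-methyl-3-oxoprop-1-en-1-olate (enolate geometry not defined) | COC(=O)C(C)=C[O-].[Cs+] | intermediate (not isolated)
15 | methyl (2E)-3-{[(2R,5E,9E)-2-ethenyl-6,10,14-trimethylpentadeca-5,9,13-trien-1-yl]oxy}-2-methylprop-2-enoate | C=C[C@@H](CC/C=C(\C)CC/C=C(\C)CCC=C(C)C)CO/C=C(\C)C(=O)OC | intermediate
16 | alkylzirconocene chloride from 15 (Cp2ZrCl on the terminal carbon of the former vinyl group) | Cl[Zr](CC[C@@H](CC/C=C(\C)CC/C=C(\C)CCC=C(C)C)CO/C=C(\C)C(=O)OC)(C1C=CC=C1)C1C=CC=C1 | intermediate (not isolated)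
17 | methyl (2E)-3-{[(2R,5E,9E)-2-(2-iodoethyl)-6,10,14-trimethylpentadeca-5,9,13-trien-1-yl]oxy}-2-methylprop-2-enoate | ICC[C@@H](CC/C=C(\C)CC/C=C(\C)CCC=C(C)C)CO/C=C(\C)C(=O)OC | intermediate
18 | methyl 2-[(2S,5R)-5-[(3E,7E)-4,8,12-trimethyltrideca-3,7,11-trien-1-yl]oxan-2-yl]prop-2-enoate | C=C(C(=O)OC)[C@@H]1CC[C@@H](CC/C=C(\C)CC/C=C(\C)CCC=C(C)C)CO1 | intermediate
19 | lithium 2-[(2S,5R)-5-[(3E,7E)-4,8,12-trimethyltrideca-3,7,11-trien-1-yl]oxan-2-yl]prop-2-enoate | C=C(C(=O)[O-])[C@@H]1CC[C@@H](CC/C=C(\C)CC/C=C(\C)CCC=C(C)C)CO1.[Li+] | intermediate (not isolated)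
20 | 2-[(2S,5R)-5-[(3E,7E)-4,8,12-trimethyltrideca-3,7,11-trien-1-yl]oxan-2-yl]prop-2-enoic acid | C=C(C(=O)O)[C@@H]1CC[C@@H](CC/C=C(\C)CC/C=C(\C)CCC=C(C)C)CO1 | target

**Totals**
Total step count: 9. Longest linear sequence: 9 steps (1 → 2 → 4 → 7 → 9 → 12 → 15 → 17 → 18 → 20).

**Steps most likely to fail, with fallbacks**

Step 8 is the riskiest. The cobalt may remove the C2 hydrogen instead of a methyl hydrogen and give the alkylidene oxane, it may dehydrohalogenate 17 before ring closure, and the trans/cis ratio may be modest. The fallback sets out from 17 and comes back at 18. Compound 17 is cyclised with Bu3SnH and AIBN (syringe pump, benzene, 80 °C), the classical tin hydride version of the same ring closure, to give the saturated ester methyl 2-[(2S,5R)-5-[(3E,7E)-4,8,12-trimethyltrideca-3,7,11-trien-1-yl]oxan-2-yl]propanoate F1 as a mixture at the α-carbon. Deprotonation with LiN(i-Pr)2 at −78 °C and trapping with PhSeBr (1.05 equiv) gives methyl 2-(phenylselanyl)-2-[(2S,5R)-5-[(3E,7E)-4,8,12-trimethyltrideca-3,7,11-trien-1-yl]oxan-2-yl]propanoate F2. Oxidation with H2O2 and pyridine at 0 °C gives the selenoxide, which eliminates towards the methyl group (syn-elimination towards an oxygen-bearing carbon is disfavoured) and delivers 18.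

Step 5 is next. The dibromide may give SN2 product, double alkylation or insufficient ee with this long Grignard reagent. The fallback sets out from 11 and comes back at 15. Grignard reagent 11 is added to methyl (2E)-4-bromobut-2-enoate with CuBr·SMe2 and Taniaphos in CH2Cl2 at −75 °C. In this substrate class the ester fixes attack at the carbon next to it and C6 enters at the ester oxidation level, giving methyl (2R,5E,9E)-2-ethenyl-6,10,14-trimethylpentadeca-5,9,13-trienoate F3. Reduction with LiAlH4 in Et2O at −78 °C, kept cold to protect the α-stereocentre, gives (2R,5E,9E)-2-ethenyl-6,10,14-trimethylpentadeca-5,9,13-trien-1-ol F4. Mitsunobu etherification of F4 with 13 (PPh3, DIAD, THF, 0 °C) then gives 15.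

Step 6 is third. The β-branched bromide may react slowly, and C-alkylation of the enolate or elimination of HBr may compete. The fallback sets out from 12 and comes back at 15. Bromide 12 is displaced with CsOAc in DMF at 60 °C, using a non-ambident and weakly basic nucleophile, to give (2R,5E,9E)-2-ethenyl-6,10,14-trimethylpentadeca-5,9,13-trien-1-yl acetate F5. Methanolysis with K2CO3 in MeOH gives the alcohol F4 already described. The C–O bond is then made from the alcohol side by Mitsunobu etherification with 13 (PPh3, DIAD, THF, 0 °C), which gives 15.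

**Further compounds**
F1 | step 8 | methyl 2-[(2S,5R)-5-[(3E,7E)-4,8,12-trimethyltrideca-3,7,11-trien-1-yl]oxan-2-yl]propanoate (both α-epimers) | COC(=O)C(C)[C@@H]1CC[C@@H](CC/C=C(\C)CC/C=C(\C)CCC=C(C)C)CO1
F2 | step 8 | methyl 2-(phenylselanyl)-2-[(2S,5R)-5-[(3E,7E)-4,8,12-trimethyltrideca-3,7,11-trien-1-yl]oxan-2-yl]propanoate (both α-epimers) | COC(=O)C(C)([Se]c1ccccc1)[C@@H]1CC[C@@H](CC/C=C(\C)CC/C=C(\C)CCC=C(C)C)CO1
F3 | step 5 | methyl (2R,5E,9E)-2-ethenyl-6,10,14-trimethylpentadeca-5,9,13-trienoate | C=C[C@@H](CC/C=C(\C)CC/C=C(\C)CCC=C(C)C)C(=O)OC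
F4 | step 5 | (2R,5E,9E)-2-ethenyl-6,10,14-trimethylpentadeca-5,9,13-trien-1-ol | C=C[C@@H](CC/C=C(\C)CC/C=C(\C)CCC=C(C)C)CO
F5 | step 6 | (2R,5E,9E)-2-ethenyl-6,10,14-trimethylpentadeca-5,9,13-trien-1-yl acetate | C=C[C@@H](CC/C=C(\C)CC/C=C(\C)CCC=C(C)C)COC(C)=O
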